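**Q: What is left at the last noon reading?**
65.5 % of the substrate, after 6.00 h, and yet that flask has slowed.

| flask | substrate | partner | catalyst | temperature | remark | time |
|---|---|---|---|---|---|---|
| summer | 0.10 M | 3 equiv | 0.2 mol% | −40 °C | run made earlier |  |
| noon | 0.15 M | 3 equiv | 0.2 mol% | −5 °C | run made earlier |  |
| epsilon | 0.20 M | 3.00 equiv | 0.2 mol% | 5 °C |  | 4.0 h |
| alpha | 0.20 M | 3.00 equiv | 0.2 mol% | 25 °C |  | 4.0 h |
| delta | 0.20 M | 3.00 equiv | 0.2 mol% | −35 °C |  | 4.0 h |
| eta | 0.20 M | 3.00 equiv | 0.2 mol% | −15 °C |  | 4.0 h |

| run | time / h | product / % |
|---|---|---|
| summer | 6.00 | 0.4 |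
| summer | 12.0 | 1.3 |
| summer | 20.0 | 3.4 |
| summer | 25.0 | 4.7 |
| summer | 30.0 | 5.8 |
| summer | 40.0 | 6.6 |
| noon | 0.500 | 5.8 |
| noon | 0.833 | 7.9 |
| noon | 1.33 | 12.8 |
| noon | 2.00 | 17.4 |
| noon | 4.00 | 27.7 |
| noon | 6.00 | 34.5 |

(readings scatter by 0.5 percentage points)

- the numbers in the tables scatter by 0.5 percentage points (one standard deviation)

1. which flask leads in amount of product, in percent of the substrate charged ("all alike" within 1.5 percentage points) (epsilon / alpha / delta / eta / all alike)
2. how much product is there at the end, in percent of the substrate charged: epsilon
3. how much product is there at the end, in percent of the substrate charged: alpha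
4. how much product is there at the end, in percent of the substrate charged: delta
5. how much product is there at the end, in percent of the substrate charged: eta

**Q: Slowed by how much?**
Take the logarithm of charged over remaining substrate. Its equally spaced noon steps shrink, which reads as a fade rate of 0.149 /h. This is a loose reading, since it carries the scatter. The readings don't say whether catalyst or partner is what fades.

**Q: What do you carry from that?**
Solve both ends. Early, the logarithm grows as pace times time, where pace is a pseudo-first-order constant. Late, it levels off, and the curve joining the two is an exponential approach. The level is the reach, pace divided by fade rate, the logarithm a flask can make before it stops. Noon reads 0.740.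

**Q: Noon ran at 0.15 M. Your flasks have 0.20 M.**
Partner and catalyst are charged per substrate. I assume pace follows their product, so it goes with the square of the concentration. I also assume the fade rate doesn't change with concentration. That gives a reach of 1.32, a roof of 73.2 % product if warmth moves pace and fade alike.

**Q: Does it? That is the weak spot.**
It is unread. Noon's fade rate over 40.0 h would make 5.96 lifetimes, yet the summer reading there stands at twice the one at 20.0 h. So the fade rate climbs with temperature, and two runs can't say whether it climbs faster than pace. I hold alpha to the roof or below and leave the lead open between alpha and epsilon.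

**Q: The forecast?**
It says alpha leads: 53 % for epsilon, 80 % for alpha, 1.3 % for delta, 21 % for eta, on the ground that “Warmer should therefore give more product”. Its alpha stands above my roof, and there we differ.

**The flask:** epsilon leads with 51.9 %, then alpha with 33.6 %, eta with 25.6 % and delta with 4.66 %.

    substrate + partner + catalyst → catalyst + product (k = 0.490 /M²/s, Ea = 49.0 kJ/mol)
    partner → decomposed reagent (k = 1.10 × 10⁻⁴ /s, Ea = 78.0 kJ/mol)
    (constants at 5 °C)

In alpha, partner is down to 0.0219 % by 2.00 h, and 66 % of the substrate stays. Its reach is 0.409, below the 1.32 scaled from noon. Epsilon reaches 0.863 by 40.0 h. A quarter of its partner should cut that reach to 0.216, or 19.4 % product. The neighbour of epsilon charged with 0.750 equiv of partner holds 16.2 % product at 4.00 h, with 12.4 % of its partner left.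

The data were generated by integration with made-up constants; noise was put on by code.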